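The dihydropyran ring (O1, C2–C6) is traced back to an oxetane. The O1–C2 bond is allylic to the ring alkene C3=C4, and C4 stands 1,3 to the oxygen-bearing C6. Returning O1 from C2 to C4 therefore leaves the four-membered ring O1–C4–C5–C6 with an alkenyl arm C3=C2–C10. In the forward direction a catalytic Lewis acid opens the strained allylic C4–O1 bond and O1 re-bonds at C2. This one operation builds the six-membered ring, the O1–C2 bond, the C3=C4 alkene and the C2 stereocentre. The precursor is a cis-2,4-disubstituted oxetane with an (E)-alkene, the finished (R)-dichloride on C6 and C10 as a silyl ether.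

Key step: step 7

Numbering used throughout: O1, C2 (bears C10), C3 (bears the ring methyl), C4, C5, C6 (bears C7; C8 = CH2Cl and C9 = CH3 on C7). Open-chain and oxetane intermediates keep these numbers.

Assumption: the antipodes of the Schiff-base ligand (step 1) and of Ipc2BCl (step 4) are those that the accepted transition-state models assign to the (R)-dichloride and to Si-face attack. Both reagents exist in both antipodal forms, so a reversed sense would be corrected by exchanging the antipode only.

Step 1
Reactants: 1 2-methylprop-2-en-1-ol (methallyl alcohol)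
Product: 2 (2R)-2,3-dichloro-2-methylpropan-1-ol
Conditions: tBuOCl (1.2 equiv), ClTi(OiPr)3 (1.1 equiv), chiral tridentate Schiff-base ligand (N-salicylidene derivative of a tert-leucine-derived 1,1-diphenyl amino alcohol, 20 mol %), hexanes, −20 °C
Reagents that add atoms: tert-butyl hypochlorite, CC(C)(C)OCl; chlorotitanium triisopropoxide, CC(C)O[Ti](Cl)(OC(C)C)OC(C)C
Why: Titanium-templated catalytic enantioselective dichlorination of an allylic alcohol: the substrate binds as its titanium alkoxide inside the chiral complex, electrophilic chlorine from the hypochlorite and titanium-bound chloride add anti across the alkene, and the ligand-defined face sets the tertiary chloride C7 as (R).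

Step 2
Reactants: 2 (2R)-2,3-dichloro-2-methylpropan-1-ol
Product: 3 (2R)-2,3-dichloro-2-methylpropanal
Conditions: Dess–Martin periodinane, CH2Cl2, 0 °C to rt; volatile, carried on as a dried solution
Reagents that add atoms: none
Why: Dess–Martin oxidation under neutral conditions; the aldehyde has no α-hydrogen, so C7 cannot epimerise and HCl cannot be lost through an enolate.

Step 3
Reactants: 4 2-[(tert-butyldimethylsilyl)oxy]acetaldehyde; 5 3-(triphenyl-λ5-phosphanylidene)butan-2-one
Product: 6 (3E)-5-[(tert-butyldimethylsilyl)oxy]-3-methylpent-3-en-2-one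
Conditions: toluene, 80 °C
Reagents that add atoms: none
Why: Wittig olefination with a stabilised α-branched keto-ylide, which should give the (E)-trisubstituted enone (C10 trans to C4), the geometry that later places C10 on the outer position of the allyl system.

Step 4
Reactants: 6 (3E)-5-[(tert-butyldimethylsilyl)oxy]-3-methylpent-3-en-2-one; 3 (2R)-2,3-dichloro-2-methylpropanal
Product: 8 (2E,6S,7R)-1-[(tert-butyldimethylsilyl)oxy]-7,8-dichloro-6-hydroxy-3,7-dimethyloct-2-en-4-one, via enol diisopinocampheylborinate 7 (not isolated)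
Conditions: (+)-Ipc2BCl, Et3N, Et2O, 0 °C; then 3, −78 to −20 °C; then MeOH, pH 7 buffer, 30% H2O2, 0 °C
Reagents that add atoms: none
Why: Reagent-controlled boron aldol of a methyl ketone: enolisation on the methyl side, then a cyclic boron transition state in which the Ipc ligands steer the enolate to the Si face of 3 and set C6 as (S); C7 gives little bias of its own because its CH3 and CH2Cl arms are similar in size, and the C6 epimer is a diastereomer that chromatography removes.

Step 5
Reactants: 8 (2E,6S,7R)-1-[(tert-butyldimethylsilyl)oxy]-7,8-dichloro-6-hydroxy-3,7-dimethyloct-2-en-4-one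
Product: 9 (2E,4S,6S,7R)-1-[(tert-butyldimethylsilyl)oxy]-7,8-dichloro-3,7-dimethyloct-2-ene-4,6-diol (1,3-anti diol)
Conditions: Me4NBH(OAc)3, MeCN/AcOH (1:1), −30 °C
Reagents that add atoms: none
Why: Evans–Saksena reduction: the acetoxyborohydride exchanges onto the C6 hydroxyl and delivers hydride to the C4 carbonyl through a chair transition state, which gives 1,2-reduction only and sets C4 as (S), anti to C6; the acidic medium leaves the chlorohydrin intact.

Step 6
Reactants: 9 (2E,4S,6S,7R)-1-[(tert-butyldimethylsilyl)oxy]-7,8-dichloro-3,7-dimethyloct-2-ene-4,6-diol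
Product: 11 (2R,4S)-2-[(2E)-4-[(tert-butyldimethylsilyl)oxy]but-2-en-2-yl]-4-[(2R)-1,2-dichloropropan-2-yl]oxetane (cis; route numbering C4 R and C6 S), via C4 oxyphosphonium hydrazide salt 10 (not isolated)
Conditions: PPh3 (1.5 equiv), DIAD (1.5 equiv), toluene (0.02 M), 0 °C to rt; chromatography on Et3N-deactivated silica
Reagents that add atoms: none
Why: Intramolecular Mitsunobu etherification (Mitsunobu-type cyclodehydration of a 1,3-diol to an oxetane, 4-exo-tet): the open allylic C4 hydroxyl is taken up as the oxyphosphonium ion and the neopentylic, chlorine-acidified C6 hydroxyl displaces it with inversion, so the anti diol gives the cis oxetane with C4 (R), and because no alkali alkoxide is formed the C6–O/C7–Cl chlorohydrin is not driven to an epoxide.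

Step 7
Reactants: 11 (2R,4S)-2-[(2E)-4-[(tert-butyldimethylsilyl)oxy]but-2-en-2-yl]-4-[(2R)-1,2-dichloropropan-2-yl]oxetane
Product: 12 tert-butyl{[(2S,6S)-6-[(2R)-1,2-dichloropropan-2-yl]-3-methyl-5,6-dihydro-2H-pyran-2-yl]methoxy}dimethylsilane (2,6-trans)
Conditions: Cu(OTf)2 (5 mol %), 4 Å molecular sieves, CH2Cl2, −40 to 0 °C; Et3N quench
Reagents that add atoms: none
Why: Cu(OTf)2 binds O1, the strained allylic C4–O1 bond stretches heterolytically (alkoxide and C2–C3–C4 allyl-cation character, no free intermediate is assumed), and O1 re-bonds at the distal terminus C2, a net suprafacial 1,3-oxygen shift driven by release of oxetane strain. The closest known reaction is the Cu(OTf)2- or phosphoric-acid-catalysed ring expansion of 2-vinyloxetanes to 3,6-dihydro-2H-pyrans. The pyran closes in a 6-endo-trig mode onto the allyl system, which is possible only from the rotamer with C5 cis to C2; with the (E)-alkene this rotamer meets only H2 and the H4/CH3 contact, so no A(1,3) penalty is paid. C2 is set by chirality transfer from C4: O1 leaves and returns on the same face, which for (4R) and an (E)-alkene with C10 on the outer position gives (2S), the 2,6-trans ring. In the sofa-like transition state reached from the cis oxetane the bulky C7 group points outward, so facial memory, sterics and the product's preference for a pseudoaxial C2 substituent beside the C3 methyl (A(1,2) strain) all favour the same isomer. The step needs return at C2 rather than C4 (C4 return only regenerates 11) and survival of the silyl ether and both chlorides, which anhydrous, cold, catalytic conditions and the inductive deactivation of C7–Cl by its oxygen and chlorine neighbours should secure.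

Step 8
Reactants: 12 tert-butyl{[(2S,6S)-6-[(2R)-1,2-dichloropropan-2-yl]-3-methyl-5,6-dihydro-2H-pyran-2-yl]methoxy}dimethylsilane
Product: 13 [(2S,6S)-6-[(2R)-1,2-dichloropropan-2-yl]-3-methyl-5,6-dihydro-2H-pyran-2-yl]methanol
Conditions: HF·pyridine, pyridine, THF, 0 °C to rt
Reagents that add atoms: none
Why: Fluoride-driven desilylation of a primary TBS ether under buffered, non-basic conditions, which should leave the allylic ring ether and both C–Cl bonds (no E2 loss of HCl) untouched.

Step 9
Reactants: 13 [(2S,6S)-6-[(2R)-1,2-dichloropropan-2-yl]-3-methyl-5,6-dihydro-2H-pyran-2-yl]methanol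
Product: 14 (2S,6S)-6-[(2R)-1,2-dichloropropan-2-yl]-3-methyl-5,6-dihydro-2H-pyran-2-carbaldehyde
Conditions: Dess–Martin periodinane, NaHCO3, CH2Cl2, 0 °C; used at once
Reagents that add atoms: none
Why: Dess–Martin oxidation under buffered neutral conditions, chosen because C2–H of the product is α to the aldehyde, allylic and α to oxygen, so acid or base would epimerise C2 or move the alkene into conjugation.

Step 10
Reactants: 14 (2S,6S)-6-[(2R)-1,2-dichloropropan-2-yl]-3-methyl-5,6-dihydro-2H-pyran-2-carbaldehyde
Product: 15 (2S,6S)-2-(dibromomethyl)-6-[(2R)-1,2-dichloropropan-2-yl]-3-methyl-5,6-dihydro-2H-pyran (target)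
Conditions: (PhO)3P (1.3 equiv), Br2 (1.2 equiv), CH2Cl2, −78 °C; then 14, −78 to 0 °C
Reagents that add atoms: bromine, BrBr
Why: Deoxygenative gem-dibromination of an aldehyde with the triphenyl phosphite–bromine reagent: phosphorus takes up the carbonyl oxygen and two bromides are delivered to C10 at low temperature without base, the slight excess of phosphite leaves no free Br2 for the C3=C4 alkene, and C2 is not touched.

Compound list
1 | 2-methylprop-2-en-1-ol | CC(=C)CO | starting material
2 | (2R)-2,3-dichloro-2-methylpropan-1-ol | OC[C@@](C)(Cl)CCl | intermediate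
3 | (2R)-2,3-dichloro-2-methylpropanal | O=C[C@@](C)(Cl)CCl | intermediate
4 | 2-[(tert-butyldimethylsilyl)oxy]acetaldehyde | CC(C)(C)[Si](C)(C)OCC=O | starting material
5 | 3-(triphenyl-λ5-phosphanylidene)butan-2-one | CC(=O)C(C)=P(c1ccccc1)(c1ccccc1)c1ccccc1 | starting material
6 | (3E)-5-[(tert-butyldimethylsilyl)oxy]-3-methylpent-3-en-2-one | CC(C)(C)[Si](C)(C)OC/C=C(\C)C(C)=O | intermediate
7 | enol diisopinocampheylborinate of 6 (boron on the C4 oxygen, C4=C5 methylene, Ipc groups from (−)-α-pinene) | CC(C)(C)[Si](C)(C)OC/C=C(\C)C(=C)OB([C@H]1C[C@H]2C[C@@H]([C@@H]1C)C2(C)C)[C@H]1C[C@H]2C[C@@H]([C@@H]1C)C2(C)C | intermediate (not isolated)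
8 | (2E,6S,7R)-1-[(tert-butyldimethylsilyl)oxy]-7,8-dichloro-6-hydroxy-3,7-dimethyloct-2-en-4-one | CC(C)(C)[Si](C)(C)OC/C=C(\C)C(=O)C[C@H](O)[C@@](C)(Cl)CCl | intermediate
9 | (2E,4S,6S,7R)-1-[(tert-butyldimethylsilyl)oxy]-7,8-dichloro-3,7-dimethyloct-2-ene-4,6-diol (anti) | CC(C)(C)[Si](C)(C)OC/C=C(\C)[C@@H](O)C[C@H](O)[C@@](C)(Cl)CCl | intermediate
10 | C4-O-triphenylphosphonium derivative of 9, hydrazide counter-ion | CC(C)(C)[Si](C)(C)OC/C=C(\C)[C@@H](O[P+](c1ccccc1)(c1ccccc1)c1ccccc1)C[C@H](O)[C@@](C)(Cl)CCl.CC(C)OC(=O)[N-]NC(=O)OC(C)C | intermediate (not isolated)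
11 | (2R,4S)-2-[(2E)-4-[(tert-butyldimethylsilyl)oxy]but-2-en-2-yl]-4-[(2R)-1,2-dichloropropan-2-yl]oxetane (cis) | CC(C)(C)[Si](C)(C)OC/C=C(\C)[C@H]1C[C@@H]([C@@](C)(Cl)CCl)O1 | intermediate
12 | tert-butyl{[(2S,6S)-6-[(2R)-1,2-dichloropropan-2-yl]-3-methyl-5,6-dihydro-2H-pyran-2-yl]methoxy}dimethylsilane (2,6-trans) | CC1=CC[C@@H]([C@@](C)(Cl)CCl)O[C@@H]1CO[Si](C)(C)C(C)(C)C | intermediate
13 | [(2S,6S)-6-[(2R)-1,2-dichloropropan-2-yl]-3-methyl-5,6-dihydro-2H-pyran-2-yl]methanol | CC1=CC[C@@H]([C@@](C)(Cl)CCl)O[C@@H]1CO | intermediate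
14 | (2S,6S)-6-[(2R)-1,2-dichloropropan-2-yl]-3-methyl-5,6-dihydro-2H-pyran-2-carbaldehyde | CC1=CC[C@@H]([C@@](C)(Cl)CCl)O[C@@H]1C=O | intermediate
15 | (2S,6S)-2-(dibromomethyl)-6-[(2R)-1,2-dichloropropan-2-yl]-3-methyl-5,6-dihydro-2H-pyran | CC1=CC[C@@H]([C@@](C)(Cl)CCl)O[C@@H]1C(Br)Br | target

Total step count: 10. Longest linear sequence: 9 (steps 1, 2, 4, 5, 6, 7, 8, 9 and 10, from 1).

Steps most likely to fail

1. Step 7. If the C4–O1 bond breaks fully before O1 reaches C2, several things can go wrong:
   - facial memory may be lost;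
   - the C5–C6 bond may cleave in a Grob sense, back to an aldehyde and a diene;
   - a proton may be lost to give a diene;
   - adventitious acid may strip the silyl ether.

   The fallback leaves the route at 8 and rejoins it at 12. Narasaka–Prasad reduction of 8 (Et2BOMe, NaBH4, THF/MeOH, −78 °C) would give the syn diol (2E,4R,6S,7R)-1-[(tert-butyldimethylsilyl)oxy]-7,8-dichloro-3,7-dimethyloct-2-ene-4,6-diol F1. In F1 the C4 hydroxyl sits on the face that O1 occupies in 11. PdCl2(MeCN)2 (divalent palladium, catalytic, THF, 0 °C) then adds the C6 hydroxyl to C2 in a 6-endo-trig oxypalladation, followed by loss of the C4 hydroxyl. This formal syn-SN2' cyclisation of a hydroxy allylic alcohol, with 1,3-chirality transfer, is established for 2,6-disubstituted dihydropyrans.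

2. Step 6. Four-membered closure is slow. Before it occurs, the oxyphosphonium ion may be attacked through the alkene terminus C2, may lose a C5 proton, or may alkylate the hydrazide. Attack at C2 anti to the leaving group would be harmless, because it leads to the same 2,6-trans ring as step 7.

   The fallback leaves the route at 9 and rejoins it at 11 by a two-stage Williamson closure instead of a redox dehydration. Selective sulfonylation of the less hindered allylic hydroxyl (Ms2O, 2,4,6-collidine, CH2Cl2, −40 °C) would give (2E,4S,6S,7R)-1-[(tert-butyldimethylsilyl)oxy]-7,8-dichloro-6-hydroxy-3,7-dimethyloct-2-en-4-yl methanesulfonate F2. F2 is kept cold and treated with LiHMDS (THF, −78 to −30 °C), which closes it by 4-exo-tet displacement with inversion. The lithium counter-ion and the low temperature are chosen to hold back attack of the C6 alkoxide on the neighbouring C7–Cl.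

3. Step 10. The α-alkoxy, β,γ-unsaturated aldehyde may enolise on the phosphorus reagent. That would lead to loss of C2–H (a bromovinyl ether or a conjugated isomer) or to epimerisation at C2, in place of the second bromide delivery.

   The fallback leaves the route at 14 and rejoins it at 15 through a hydrazone. Condensation with 1,2-bis(tert-butyldimethylsilyl)hydrazine (Sc(OTf)3, catalytic, CH2Cl2, 0 °C) would give the N-silyl hydrazone (E)-1-(tert-butyldimethylsilyl)-2-{[(2S,6S)-6-[(2R)-1,2-dichloropropan-2-yl]-3-methyl-5,6-dihydro-2H-pyran-2-yl]methylidene}hydrazine F3. CuBr2 with Et3N in MeOH then oxidises F3 by way of the diazo compound to the gem-dibromide with loss of nitrogen, a known conversion of aldehyde hydrazones.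

Further compounds
F1 | step 7 | (2E,4R,6S,7R)-1-[(tert-butyldimethylsilyl)oxy]-7,8-dichloro-3,7-dimethyloct-2-ene-4,6-diol (syn) | CC(C)(C)[Si](C)(C)OC/C=C(\C)[C@H](O)C[C@H](O)[C@@](C)(Cl)CCl
F2 | step 6 | (2E,4S,6S,7R)-1-[(tert-butyldimethylsilyl)oxy]-7,8-dichloro-6-hydroxy-3,7-dimethyloct-2-en-4-yl methanesulfonate | CC(C)(C)[Si](C)(C)OC/C=C(\C)[C@@H](OS(C)(=O)=O)C[C@H](O)[C@@](C)(Cl)CCl
F3 | step 10 | (E)-1-(tert-butyldimethylsilyl)-2-{[(2S,6S)-6-[(2R)-1,2-dichloropropan-2-yl]-3-methyl-5,6-dihydro-2H-pyran-2-yl]methylidene}hydrazine | CC1=CC[C@@H]([C@@](C)(Cl)CCl)O[C@@H]1/C=N/N[Si](C)(C)C(C)(C)C
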